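Start with a subtraction that needs no computer: take substrate and product from 100, and the remainder is substrate no longer in either column.

the same everywhere: substrate 0.20 mM

| flask | partner | free catalyst | remark |
|---|---|---|---|
| elm | 0.15 mM | 40 µM | run made earlier |
| birch | 0.22 mM | 40 µM | run made earlier |
| ash | 0.30 mM | 20 µM | run made earlier |
| flask | 0.300 mM | 40 µM |  |

| run | time / min | product / % | substrate / % |
|---|---|---|---|
| elm | 0.200 | 19.0 | 71.5 |
| elm | 0.333 | 29.8 | 59.9 |
| elm | 0.417 | 35.1 | 53.9 |
| elm | 0.667 | 46.4 | 41.1 |
| elm | 1.00 | 55.0 | 30.9 |
| elm | 1.50 | 60.5 | 22.9 |
| elm | 2.50 | 64.7 | 16.3 |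
| birch | 0.333 | 35.6 | 56.1 |
| birch | 0.667 | 56.5 | 33.8 |
| birch | 1.00 | 67.7 | 22.4 |
| birch | 1.33 | 74.1 | 15.1 |
| birch | 1.50 | 75.5 | 12.7 |
| birch | 2.00 | 80.3 | 7.1 |
| birch | 2.50 | 82.7 | 4.5 |
| ash | 0.200 | 14.0 | 83.3 |
| ash | 0.667 | 39.3 | 57.1 |
| ash | 1.00 | 50.3 | 44.9 |
| ash | 1.50 | 61.8 | 32.8 |
| ash | 2.50 | 73.7 | 19.5 |

(readings scatter by 0.3 percentage points)



* apparent order in partner when 50% of the substrate are converted (percent change of the rate of making product for one percent more partner charged)
* apparent order in free catalyst when 50% of the substrate are converted (percent change of the rate of making product for one percent more free catalyst charged)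

1. Do it for the ash run. At 2.50 min the remainder is 6.80%, against 2.70% at 0.200 min, so it grows as the run goes on. Read it as substrate carried off with catalyst, one for one; working forms are counted in it too.

2. Divide by the substrate converted. This gives L = 0.0845, the loss ratio, catalyst lost per substrate converted.

3. Turn the partner down. At their last readings, elm gives L = 0.227 and birch 0.134, so between these two runs, whose charges differ in partner, L is higher in elm, the run with less partner. Ash differs from both in partner and in catalyst charge, so hold it apart here.

4. Carry L to the flask, which has the substrate and partner charges of ash. Assume that the catalyst charge leaves L unchanged. At 50% conversion my estimate of the lost catalyst is then Z = 8.45 µM of the charge C = 40 µM.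

5. Turn the catalyst. Take the rate as proportional to C − Z, with Z following the substrate converted and not the charge. The order in catalyst is then C/(C − Z) = 1.27.

6. Turn the partner. Solve the two ends of my reckoning: with scarce partner I take the order from waiting as one, with plentiful partner as zero. Join them, then add the saved catalyst, Z/(C − Z) = 0.268, taking Z as inverse to partner. My guess for the waiting term brings the order to about 0.5.

7. The forecast says 0.6 in partner and 1.2 in catalyst, holding that “dead catalyst is set by conversion”. The flask gives 0.46 in partner and 1.2 in catalyst.

    substrate + free catalyst → catalyst intermediate A (k = 1110 /M/s)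
    partner + catalyst intermediate A → catalyst intermediate B (k = 2810 /M/s)
    catalyst intermediate B → free catalyst + product (k = 1.17 /s)
    catalyst intermediate A → spent catalyst (k = 0.0505 /s)

8. At 0.370 min in the flask, catalyst intermediate A is used by partner 12 times as fast as it turns into spent catalyst, so at that moment a share 0.0783 of its use goes to spent catalyst. At 3.00 min the flask holds 0.0842 of spent catalyst per substrate converted, and the L read from ash was 0.0845. In the simulated run of this flask with twice the partner, taking L at half its value raises C − Z by a factor 1.13, and the rate rises by a factor 1.23.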